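## Retrosynthetic overview

1. Target 18 ⇐ O‑demethylation, syn‑dehydration, double formylation and hydrogenation ⇐ tetracyclic isopulegol‑type alcohol 14, in which rings A–D are complete.
2. Key disconnection (step 9): two bonds of 14 are cut together, spiro C–C(H)(O) at the B/C fusion and C(H)(OH)–C(H)(isopropenyl) in ring D. This unzips rings C and D to the bicyclic chroman acetal 12, which carries one open chain.
3. Enabling feature: the spiro carbon lies between the pyran O–CH (B/C fusion, acetal level) and the vinylic CH of ring D (aldehyde level). It is therefore the α‑carbon of an aldehyde that can attack an oxocarbenium ion. Ring D with its CH3 and isopropyl groups is a p‑menth‑3‑ene, that is, the ten carbons and the stereocentre of (R)‑citronellal, re‑closed by the citronellal→isopulegol ene reaction.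
4. 12 ⇐ enal 11 ⇐ aldehyde 7 + citronellal aldimine 9 (directed aldol condensation). 7 ⇐ citropten 1 by asymmetric conjugate addition of isobutyl, then allylation, then methylation trans to isobutyl.
5. Ring order: A and B come with citropten (B stays closed as lactone → acetal → ether). Ring C and then ring D, the last ring, close in step 9.

Key step: step 9

Assumption: the C‑2 lactol/acetal centre in 5–7 and 10–12, the two new centres in 10 and the enol ether geometry in 12 are carried as mixtures. All of them are erased in steps 7–9, so they are left undefined in the SMILES.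

## Route

Step 1
Reactants: 1 citropten (5,7‑dimethoxycoumarin)
Product: 2 (4R)‑5,7‑dimethoxy‑4‑(2‑methylpropyl)chroman‑2‑one
Conditions: i‑BuMgBr, CuBr·SMe2 (5 mol %), Josiphos‑type ferrocenyl diphosphine (6 mol %, the enantiomer that gives 4R), t‑BuOMe/CH2Cl2, −72 °C; aq. work‑up
Reagents that add atoms: isobutylmagnesium bromide, CC(C)C[Mg]Br
Why: Copper‑catalysed asymmetric conjugate addition of a Grignard reagent to a coumarin, a known substrate class for ferrocenyl‑diphosphine/Cu(I) catalysts; the chiral ligand decides which face of C‑4 receives isobutyl and so sets the benzylic stereocentre as (R).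

Step 2
Reactants: 2 (4R)‑5,7‑dimethoxy‑4‑(2‑methylpropyl)chroman‑2‑one
Product: 3 (3R,4R)‑3‑allyl‑5,7‑dimethoxy‑4‑(2‑methylpropyl)chroman‑2‑one (allyl trans to isobutyl)
Conditions: LiHMDS, THF, −78 °C; allyl bromide, −78 → −40 °C
Reagents that add atoms: allyl bromide, C=CCBr
Why: Alkylation of the lactone lithium enolate at low temperature; allyl bromide enters anti to the pseudo‑axial isobutyl group, and although this centre is flattened again in step 3, putting allyl on first is what lets methyl come last.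

Step 3
Reactants: 3 (3R,4R)‑3‑allyl‑5,7‑dimethoxy‑4‑(2‑methylpropyl)chroman‑2‑one
Product: 4 (3S,4S)‑3‑allyl‑5,7‑dimethoxy‑3‑methyl‑4‑(2‑methylpropyl)chroman‑2‑one (methyl trans, allyl cis to isobutyl)
Conditions: LiHMDS, THF/DMPU, −78 °C; MeI, −78 → −30 °C
Reagents that add atoms: iodomethane, CI
Why: Second enolate alkylation: the isobutyl group, held pseudo‑axial by the peri methoxy group, shields one face of the planar enolate, so methyl iodide adds trans to it and the quaternary centre forms with methyl trans and allyl cis to isobutyl, as in the target.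

Step 4
Reactants: 4 (3S,4S)‑3‑allyl‑5,7‑dimethoxy‑3‑methyl‑4‑(2‑methylpropyl)chroman‑2‑one
Product: 6 (3S,4S)‑3‑allyl‑2,5,7‑trimethoxy‑3‑methyl‑4‑(2‑methylpropyl)chroman, via lactol 5 (not isolated)
Conditions: DIBAL‑H, CH2Cl2, −78 °C, aq. work‑up; then MeOH, PPTS (cat.), rt
Reagents that add atoms: methanol, CO
Why: Partial reduction of a lactone with DIBAL‑H stops at the aluminium hemiacetal at −78 °C, and acid‑catalysed exchange with methanol gives the base‑stable cyclic methyl acetal, so ring B stays closed, the future O–CH carbon reaches its final oxidation level and the leaving group for step 9 is in place.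

Step 5
Reactants: 6 (3S,4S)‑3‑allyl‑2,5,7‑trimethoxy‑3‑methyl‑4‑(2‑methylpropyl)chroman
Product: 7 2‑[(3S,4S)‑2,5,7‑trimethoxy‑3‑methyl‑4‑(2‑methylpropyl)chroman‑3‑yl]acetaldehyde
Conditions: OsO4 (cat.), NaIO4, 2,6‑lutidine, dioxane/H2O, rt
Reagents that add atoms: sodium periodate, [Na+].[O-]I(=O)(=O)=O
Why: Lemieux–Johnson oxidation cleaves the only alkene to the aldehyde under near‑neutral conditions that spare the acetal and, unlike ozone, the electron‑rich arene.

Step 6
Reactants: 8 (R)‑citronellal
Product: 9 N‑cyclohexyl aldimine of (R)‑citronellal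
Conditions: cyclohexylamine, 4 Å MS, Et2O, 0 °C → rt
Reagents that add atoms: cyclohexylamine, NC1CCCCC1
Why: Simple condensation of an aldehyde with a primary amine; the stereocentre is β to the C=N bond and is not touched.

Step 7
Reactants: 7 2‑[(3S,4S)‑2,5,7‑trimethoxy‑3‑methyl‑4‑(2‑methylpropyl)chroman‑3‑yl]acetaldehyde; 9 N‑cyclohexyl aldimine of (R)‑citronellal
Product: 11 (2E,3R)‑2‑{2‑[(3S,4S)‑2,5,7‑trimethoxy‑3‑methyl‑4‑(2‑methylpropyl)chroman‑3‑yl]ethylidene}‑3,7‑dimethyloct‑6‑enal, via hydroxy aldimine 10 (not isolated)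
Conditions: 9, LDA, THF, −78 °C; 7, −78 °C; then AcOH/H2O/THF, 40 °C
Reagents that add atoms: water, O
Why: Wittig directed aldol condensation: the lithio‑azaenolate of 9 adds to 7 without self‑condensation of either aldehyde, and mild acid hydrolyses the imine while the ammonium acetate formed promotes β‑elimination to the conjugated (E)‑enal, which joins the C19 and C10 halves.

Step 8
Reactants: 11 the (2E,3R)‑enal
Product: 12 triethylsilyl enol ether of the saturated aldehyde (triethyl{[(3R)‑2‑{2‑[(3S,4S)‑2,5,7‑trimethoxy‑3‑methyl‑4‑(2‑methylpropyl)chroman‑3‑yl]ethyl}‑3,7‑dimethylocta‑1,6‑dien‑1‑yl]oxy}silane)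
Conditions: Et3SiH, RhCl(PPh3)3 (cat.), THF, 50 °C
Reagents that add atoms: triethylsilane, CC[SiH](CC)CC
Why: Rhodium‑catalysed 1,4‑hydrosilylation of an enal with a monohydrosilane gives the silyl enol ether regiospecifically at the fully substituted α‑carbon, without base, and leaves the trisubstituted alkene and the acetal alone.

Step 9
Reactants: 12 triethylsilyl enol ether
Product: 14 (1R,2S,3S,3a′R,6R,9′R,9a′S)‑6′,8′‑dimethoxy‑6,9a′‑dimethyl‑9′‑(2‑methylpropyl)‑3‑(prop‑1‑en‑2‑yl)‑1′,2′,3a′,9′‑tetrahydrospiro[cyclohexane‑1,3′‑cyclopenta[b]chromen]‑2‑ol, via tricyclic aldehyde 13 (not isolated)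
Conditions: Sc(OTf)3 (15 mol %), 4 Å MS, CH2Cl2, −78 → −20 °C
Reagents that add atoms: none
Why: Sc(OTf)3 ionises the C‑2 methoxy acetal of ring B to the aryl‑stabilised oxocarbenium ion, the tethered silyl enol ether attacks it through its fully substituted α‑carbon (intramolecular Mukaiyama‑type acetal substitution, 5‑(enolexo)‑exo‑trig, closes ring C), silyl transfer to methoxide frees the neopentyl aldehyde 13, and the same Lewis acid then drives its type‑I carbonyl‑ene reaction with the trisubstituted alkene (6‑exo‑trig through a chair, closes ring D last). The closest known reaction types are Lewis‑acid coupling of silyl enol ethers with 2‑alkoxychromans and other acetals, Mukaiyama aldol–Prins cascades and the Sc(OTf)3‑catalysed citronellal→isopulegol cyclisation. The O–CH centre is fixed by the two‑carbon tether, which can reach the cation only from the face of C‑3 that carries it, so B/C becomes cis‑fused with H syn to the angular methyl group. The spiro centre is set in an open transition state in which the sec‑alkyl chain lies anti to the bond to quaternary C‑3 and the silyloxyvinyl carbon lies antiperiplanar to C=O+, which places CHO on the convex face (syn to H and CH3) and the chain on the concave face, as in the target. The carbinol and isopropenyl centres follow from the all‑equatorial chair dictated by the (R)‑methyl group of citronellal and are erased in steps 10 and 12. The step needs loss of methoxide rather than ring opening of B (endocyclic ionisation is undone by internal return of the tethered phenoxide, whereas methoxide leaves for good) and the enol ether rather than the alkene as first nucleophile (five‑ against nine‑membered closure and far higher nucleophilicity).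

Step 10
Reactants: 14 tetracyclic homoallylic alcohol
Product: 15 (1R,2S,3S,3a′R,6R,9′R,9a′S)‑3‑isopropyl analogue of 14 (menthol‑type alcohol)
Conditions: H2 (1 atm), Pd/C, EtOAc, rt
Reagents that add atoms: none
Why: Heterogeneous hydrogenation; the 1,1‑disubstituted isopropenyl alkene is the only reducible group and no stereocentre is formed or touched.

Step 11
Reactants: 15 menthol‑type alcohol
Product: 16 5′,7′‑dicarbaldehyde of 15
Conditions: Cl2CHOMe, TiCl4, CH2Cl2, −78 → 0 °C; then aq. HCl
Reagents that add atoms: dichloromethyl methyl ether, COC(Cl)Cl; water, O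
Why: Rieche formylation of the two remaining aromatic CH positions, each activated by two flanking oxygen substituents; it is run before any alkene is present, and the hindered secondary alcohol is only parked as its titanium alkoxide and is released on work‑up.

Step 12
Reactants: 16 dialdehyde alcohol
Product: 17 di‑O‑methyl ether of the target
Conditions: Burgess reagent, toluene, 80 °C
Reagents that add atoms: none
Why: Burgess dehydration (syn‑elimination of the sulfamate): one neighbour of the carbinol carbon is the quaternary spiro carbon, so the only β‑hydrogen is the one on the isopropyl‑bearing carbon, which is cis to the equatorial oxygen, and the alkene can form only in the required position.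

Step 13
Reactants: 17 di‑O‑methyl ether of the target
Product: 18 target, (1R,3a′R,6R,9′R,9a′S)‑6′,8′‑dihydroxy‑3‑isopropyl‑6,9a′‑dimethyl‑9′‑(2‑methylpropyl)‑1′,2′,3a′,9′‑tetrahydrospiro[cyclohex‑2‑ene‑1,3′‑cyclopenta[b]chromene]‑5′,7′‑dicarbaldehyde
Conditions: BCl3, CH2Cl2, −78 → 0 °C; then H2O
Reagents that add atoms: none
Why: Chelation‑assisted aryl methyl ether cleavage: each methoxy group is ortho to a formyl group, so BCl3 binds in a six‑membered chelate and chloride removes methyl, while the doubly neopentyl O–CH bond of the pyran resists and no stereocentre is touched.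

## Compound list

1 | citropten (5,7‑dimethoxycoumarin) | COc1cc(OC)c2C=CC(=O)Oc2c1 | starting material
2 | (4R)‑5,7‑dimethoxy‑4‑(2‑methylpropyl)chroman‑2‑one | CC(C)C[C@H]1c2c(OC)cc(OC)cc2OC(=O)C1 | intermediate
3 | (3R,4R)‑3‑allyl‑5,7‑dimethoxy‑4‑(2‑methylpropyl)chroman‑2‑one | CC(C)C[C@H]1c2c(OC)cc(OC)cc2OC(=O)[C@@H]1CC=C | intermediate
4 | (3S,4S)‑3‑allyl‑5,7‑dimethoxy‑3‑methyl‑4‑(2‑methylpropyl)chroman‑2‑one | CC(C)C[C@H]1c2c(OC)cc(OC)cc2OC(=O)[C@@]1(C)CC=C | intermediate
5 | (3S,4S)‑3‑allyl‑5,7‑dimethoxy‑3‑methyl‑4‑(2‑methylpropyl)chroman‑2‑ol (lactol, anomers) | CC(C)C[C@H]1c2c(OC)cc(OC)cc2OC(O)[C@@]1(C)CC=C | intermediate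
6 | (3S,4S)‑3‑allyl‑2,5,7‑trimethoxy‑3‑methyl‑4‑(2‑methylpropyl)chroman (anomers) | CC(C)C[C@H]1c2c(OC)cc(OC)cc2OC(OC)[C@@]1(C)CC=C | intermediate
7 | 2‑[(3S,4S)‑2,5,7‑trimethoxy‑3‑methyl‑4‑(2‑methylpropyl)chroman‑3‑yl]acetaldehyde | CC(C)C[C@H]1c2c(OC)cc(OC)cc2OC(OC)[C@@]1(C)CC=O | intermediate
8 | (R)‑citronellal | C[C@H](CCC=C(C)C)CC=O | starting material
9 | N‑cyclohexyl aldimine of (R)‑citronellal | C[C@H](CCC=C(C)C)CC=NC1CCCCC1 | intermediate
10 | β‑hydroxy aldimine (aldol adduct of 7 and 9) | CC(C)C[C@H]1c2c(OC)cc(OC)cc2OC(OC)[C@@]1(C)CC(O)C(C=NC1CCCCC1)[C@H](C)CCC=C(C)C | intermediate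
11 | (2E,3R)‑2‑{2‑[(3S,4S)‑2,5,7‑trimethoxy‑3‑methyl‑4‑(2‑methylpropyl)chroman‑3‑yl]ethylidene}‑3,7‑dimethyloct‑6‑enal | CC(C)C[C@H]1c2c(OC)cc(OC)cc2OC(OC)[C@@]1(C)C/C=C(/C=O)[C@H](C)CCC=C(C)C | intermediate
12 | triethylsilyl enol ether (E/Z) of the saturated aldehyde | CC(C)C[C@H]1c2c(OC)cc(OC)cc2OC(OC)[C@@]1(C)CCC(=CO[Si](CC)(CC)CC)[C@H](C)CCC=C(C)C | intermediate
13 | (3S,3aR,9R,9aS)‑6,8‑dimethoxy‑9a‑methyl‑3‑[(2R)‑6‑methylhept‑5‑en‑2‑yl]‑9‑(2‑methylpropyl)‑1,2,3,3a,9,9a‑hexahydrocyclopenta[b]chromene‑3‑carbaldehyde | CC(C)C[C@H]1c2c(OC)cc(OC)cc2O[C@@H]2[C@@]1(C)CC[C@]2(C=O)[C@H](C)CCC=C(C)C | intermediate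
14 | tetracyclic homoallylic alcohol (1R,2S,3S,3a′R,6R,9′R,9a′S) | CC(C)C[C@H]1c2c(OC)cc(OC)cc2O[C@@H]2[C@@]1(C)CC[C@@]21[C@@H](O)[C@H](C(C)=C)CC[C@H]1C | intermediate
15 | tetracyclic menthol‑type alcohol (3‑isopropyl) | CC(C)C[C@H]1c2c(OC)cc(OC)cc2O[C@@H]2[C@@]1(C)CC[C@@]21[C@@H](O)[C@H](C(C)C)CC[C@H]1C | intermediate
16 | 5′,7′‑dicarbaldehyde of 15 | CC(C)C[C@H]1c2c(OC)c(C=O)c(OC)c(C=O)c2O[C@@H]2[C@@]1(C)CC[C@@]21[C@@H](O)[C@H](C(C)C)CC[C@H]1C | intermediate
17 | di‑O‑methyl ether of the target | CC(C)C[C@H]1c2c(OC)c(C=O)c(OC)c(C=O)c2O[C@@H]2[C@@]1(C)CC[C@@]21C=C(C(C)C)CC[C@H]1C | intermediate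
18 | target CNP0121396.1 | CC(C)C[C@H]1c2c(O)c(C=O)c(O)c(C=O)c2O[C@@H]2[C@@]1(C)CC[C@@]21C=C(C(C)C)CC[C@H]1C | target

## Step count

Total step count: 13. Longest linear sequence: 12 (steps 1–5 and 7–13).

## Steps most likely to fail

1. Step 9. The first C–C bond formation may discriminate poorly between the side chain and the silyloxyvinyl group at the enol carbon, which would erode the spiro centre. Protodesilylation of the enol ether may also occur before cyclisation.
The fallback sets out from 7 and 8 and comes back at 14. It replaces the formyl‑level nucleophile by a nitrile and closes rings C and D in separate operations, D still last.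
   - Aldehyde 8 is converted with iodine in aqueous ammonia into (R)‑citronellonitrile F1.
   - Aldehyde 7 is reduced (NaBH4) to the primary alcohol F2, which I2, PPh3 and imidazole turn into the primary iodide F3.
   - The lithio anion of F1 (LDA) is alkylated with F3 to the α‑branched nitrile F4.
   - LDA/TBSCl then gives the N‑silyl ketene imine F5. Its rod‑shaped C=C=N unit leaves the side chain as the only bulky group at the nucleophilic carbon.
   - TMSOTf closes ring C to the tricyclic nitrile F6.
   - DIBAL‑H and hydrolysis give aldehyde 13, now isolated, and Me2AlCl closes ring D by the ene reaction to 14.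

2. Step 1. Conversion may be low and facial selectivity eroded, because the 5‑ and 7‑methoxy groups deactivate the acceptor and the peri methoxy group crowds C‑4.
The fallback sets out from 1 and comes back at 2. It sets the stereocentre by hydride transfer instead of alkyl transfer.
   - Copper(I)‑promoted addition without ligand (i‑BuMgBr, CuI, TMSCl) gives the racemic lactone F7.
   - DDQ in refluxing dioxane dehydrogenates it to 4‑isobutyl‑5,7‑dimethoxycoumarin F8.
   - Ligated copper hydride (Cu(OAc)2, DTBM‑SEGPHOS, diethoxymethylsilane, t‑BuOH) reduces this in 1,4‑ and then 1,2‑fashion to the (4R)‑lactol F9.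
   - TEMPO/PhI(OAc)2 oxidises F9 to 2.

3. Step 12. The crowded sulfamate may collapse by ionisation, with a Wagner–Meerwein shift of a bond of the spiro carbon, instead of undergoing syn‑elimination.
The fallback sets out from 16 and comes back at 17. It avoids any cation next to the spiro centre.
   - Dess–Martin periodinane gives the ketone F10.
   - KHMDS and Comins' reagent give the enol triflate F11; only the isopropyl‑bearing side can enolise.
   - Palladium‑catalysed formate reduction (Pd(OAc)2, PPh3, HCO2H, Bu3N, DMF) replaces triflate by hydrogen to give 17.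

## Further compounds

F1 | step 9 | (R)‑citronellonitrile, (3R)‑3,7‑dimethyloct‑6‑enenitrile | C[C@H](CCC=C(C)C)CC#N
F2 | step 9 | 2‑[(3S,4S)‑2,5,7‑trimethoxy‑3‑methyl‑4‑(2‑methylpropyl)chroman‑3‑yl]ethanol | CC(C)C[C@H]1c2c(OC)cc(OC)cc2OC(OC)[C@@]1(C)CCO
F3 | step 9 | (3S,4S)‑3‑(2‑iodoethyl)‑2,5,7‑trimethoxy‑3‑methyl‑4‑(2‑methylpropyl)chroman | CC(C)C[C@H]1c2c(OC)cc(OC)cc2OC(OC)[C@@]1(C)CCI
F4 | step 9 | α‑branched nitrile (α‑epimers) | CC(C)C[C@H]1c2c(OC)cc(OC)cc2OC(OC)[C@@]1(C)CCC(C#N)[C@H](C)CCC=C(C)C
F5 | step 9 | N‑(tert‑butyldimethylsilyl) ketene imine | CC(C)C[C@H]1c2c(OC)cc(OC)cc2OC(OC)[C@@]1(C)CCC(=C=N[Si](C)(C)C(C)(C)C)[C@H](C)CCC=C(C)C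
F6 | step 9 | tricyclic nitrile (3R,3aR,9R,9aS) | CC(C)C[C@H]1c2c(OC)cc(OC)cc2O[C@@H]2[C@@]1(C)CC[C@]2(C#N)[C@H](C)CCC=C(C)C
F7 | step 1 | racemic 5,7‑dimethoxy‑4‑(2‑methylpropyl)chroman‑2‑one | CC(C)CC1CC(=O)Oc2cc(OC)cc(OC)c12
F8 | step 1 | 4‑isobutyl‑5,7‑dimethoxycoumarin | CC(C)CC1=CC(=O)Oc2cc(OC)cc(OC)c12
F9 | step 1 | (4R)‑5,7‑dimethoxy‑4‑(2‑methylpropyl)chroman‑2‑ol | CC(C)C[C@H]1c2c(OC)cc(OC)cc2OC(O)C1
F10 | step 12 | ring‑D ketone of 16 | CC(C)C[C@H]1c2c(OC)c(C=O)c(OC)c(C=O)c2O[C@@H]2[C@@]1(C)CC[C@@]21C(=O)[C@H](C(C)C)CC[C@H]1C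
F11 | step 12 | ring‑D enol triflate | CC(C)C[C@H]1c2c(OC)c(C=O)c(OC)c(C=O)c2O[C@@H]2[C@@]1(C)CC[C@@]21C(OS(=O)(=O)C(F)(F)F)=C(C(C)C)CC[C@H]1C
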